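**Retrosynthetic overview**

1. Target 15 ⇐ 13 by cross-metathesis (vinyl → isobutenyl at C6'), and 13 ⇐ 12 by Shi epoxidation: the 2',3'-oxirane, with CH2OAr cis to CH3, is read as an (E)-trisubstituted allyl aryl ether.
2. 12 ⇐ acid 11 + (E)-iodoalkene 7: the bond between the O–CH2 carbon (C1') and the future oxirane CH (C2') is made by decarboxylative Ni/photoredox coupling. This is a radical union of two acceptor-type carbons (an O–CH2–CO2H carbon and an I–CH= carbon); CO2H is the traceless activating group and the olefin is the lower oxidation level of the oxirane.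
3. Enabling feature: C1' is a methylene flanked by the phenolic O-7 of the 2H-chromen-2-one, whose lone pair stabilises the radical left at C1' on loss of CO2; its neighbour C2' is an oxirane CH that can be carried as an sp2 C–I carbon.
4. 7 ⇐ acrolein + propargyl bromide (Barbier propargylation; Sharpless kinetic resolution sets C5'; Negishi carboalumination sets the E-olefin and the C3' methyl). 11 ⇐ hydrangetin + tert-butyl bromoacetate.
5. Ring order: the coumarin bicycle is bought intact; the oxirane is the only ring formed (step 7), after the fragment union.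

Key step: step 6

Assumption: 7-hydroxy-8-methoxycoumarin (hydrangetin) is taken as purchasable; side-chain carbons are called C1'–C7' from the ether CH2 outwards.

**Route**

Step 1
Reactants: 1 acrolein (prop-2-enal); 2 propargyl bromide (3-bromoprop-1-yne)
Product: 4 rac-hex-1-en-5-yn-3-ol, via allenylzinc bromide 3 (not isolated)
Conditions: Zn dust, THF, 0 °C; then 1, −78 → 0 °C; aqueous work-up
Reagents that add atoms: none
Why: Zinc-mediated Barbier-type propargylation, in which 2 and zinc should give allenylzinc bromide 3 that adds to the aldehyde carbon of 1 through an SE2' six-membered transition state to give the homopropargylic 1,2-adduct; the carbinol is formed racemic and is resolved in step 2.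

Step 2
Reactants: 4 rac-hex-1-en-5-yn-3-ol
Product: 5 (3R)-hex-1-en-5-yn-3-ol
Conditions: Ti(OiPr)4 (10 mol%), L-(+)-DIPT (15 mol%), t-BuOOH (0.6 equiv), 4 Å MS, CH2Cl2, −20 °C, run past half conversion
Reagents that add atoms: none
Why: Sharpless kinetic resolution of a 1-alken-3-ol, in which L-(+)-tartrate should epoxidise the (S)-enantiomer much faster (to the erythro epoxy alcohol), so that the (R)-alcohol, whose carbinol carbon becomes C5' of the target, is recovered enantioenriched.

Step 3
Reactants: 5 (3R)-hex-1-en-5-yn-3-ol
Product: 7 (1E,4R)-1-iodo-2-methylhexa-1,5-dien-4-ol, via alkenyldimethylalane aluminium alkoxide 6 (not isolated)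
Conditions: AlMe3 (3 equiv), Cp2ZrCl2 (0.25 equiv), CH2Cl2, 0 °C → rt; then I2, THF, −30 → 0 °C; aqueous Rochelle salt
Reagents that add atoms: trimethylaluminium, C[Al](C)C; iodine, II
Why: Negishi zirconium-catalysed carboalumination, in which (after the hydroxyl is capped as its aluminium alkoxide) Me–Al should add syn across the terminal alkyne with aluminium on the terminal carbon, and iodinolysis of the C–Al bond with retention should give the (E)-iodoalkene (I cis to CH3); the alkyne reacts far faster than the unactivated vinyl group and the carbinol centre is not touched.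

Step 4
Reactants: 8 7-hydroxy-8-methoxy-2H-chromen-2-one (hydrangetin); 9 tert-butyl bromoacetate
Product: 10 tert-butyl 2-[(8-methoxy-2-oxo-2H-chromen-7-yl)oxy]acetate
Conditions: K2CO3, acetone, reflux
Reagents that add atoms: none
Why: Williamson O-alkylation (SN2) of the acidic 7-OH with an α-bromo ester, which installs the future C1' together with its carboxyl activating group.

Step 5
Reactants: 10 tert-butyl 2-[(8-methoxy-2-oxo-2H-chromen-7-yl)oxy]acetate
Product: 11 2-[(8-methoxy-2-oxo-2H-chromen-7-yl)oxy]acetic acid
Conditions: TFA–CH2Cl2 (1:2), rt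
Reagents that add atoms: none
Why: Acidolysis of the tert-butyl ester (loss of 2-methylpropene via the tert-butyl cation) should free the acid while the lactone and the aryl ethers, stable to anhydrous acid, survive.

Step 6
Reactants: 11 2-[(8-methoxy-2-oxo-2H-chromen-7-yl)oxy]acetic acid; 7 (1E,4R)-1-iodo-2-methylhexa-1,5-dien-4-ol
Product: 12 7-{[(2E,5R)-5-hydroxy-3-methylhepta-2,6-dien-1-yl]oxy}-8-methoxy-2H-chromen-2-one
Conditions: Ir[dF(CF3)ppy]2(dtbbpy)PF6 (1 mol%), NiCl2·glyme (10 mol%), dtbbpy (12 mol%), Cs2CO3 (1 equiv), degassed DMSO, blue LEDs (450 nm), 25 °C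
Reagents that add atoms: none
Why: The excited Ir(III) photocatalyst oxidises the caesium carboxylate of 11, which loses CO2 to give the α-aryloxymethyl radical at C1' (stabilised by the lone pair of the coumarin O-7), while Ni(0)–dtbbpy inserts into the C–I bond of 7; radical capture at Ni(II) and reductive elimination from Ni(III) forge the C1'–C2' bond, and Ir(II) returns Ni(I) to Ni(0). The closest known reaction type is the metallaphotoredox decarboxylative C(sp3)–C(sp2) cross-coupling of α-oxy carboxylic acids with vinyl halides. No ring is closed and no stereocentre is created; the stereochemical element the step must deliver is the E geometry of the C2'=C3' olefin, which is retained from 7 because oxidative addition and reductive elimination at an alkenyl–nickel centre are stereoretentive, while the C5' carbinol is a spectator. The step also needs capture of the C1' radical by nickel to outrun its Giese addition to the C3=C4 bond of a coumarin, which the electron-rich 7,8-dioxygenated coumarin (a poor radical acceptor) and the raised nickel loading should secure; the ArOCH2–Ni unit has no β-hydrogen, so β-hydride elimination cannot intervene. The E-olefin fixed here encodes the relative configuration of both oxirane stereocentres set in step 7.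

Step 7
Reactants: 12 7-{[(2E,5R)-5-hydroxy-3-methylhepta-2,6-dien-1-yl]oxy}-8-methoxy-2H-chromen-2-one
Product: 13 7-({(2R,3R)-3-[(2R)-2-hydroxybut-3-en-1-yl]-3-methyloxiran-2-yl}methoxy)-8-methoxy-2H-chromen-2-one
Conditions: D-fructose-derived Shi ketone (30 mol%), Oxone, K2CO3, n-Bu4NHSO4 (cat.), MeCN–CH2(OMe)2 / aq. Na2B4O7–Na2EDTA buffer (pH ≈ 10.5), 0 °C
Reagents that add atoms: potassium peroxymonosulfate (Oxone), [K+].[O-]S(=O)(=O)OO
Why: Shi asymmetric epoxidation, in which the chiral dioxirane transfers oxygen to the (E)-trisubstituted C2'=C3' olefin through the spiro transition state, the D-fructose-derived ketone giving the (2'R,3'R) oxirane and syn-addition to the E-olefin placing CH2OAr cis to CH3; the monosubstituted vinyl group and the electron-poor coumarin C3=C4 bond should react much more slowly and C5' is unaffected.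

Step 8
Reactants: 13 7-({(2R,3R)-3-[(2R)-2-hydroxybut-3-en-1-yl]-3-methyloxiran-2-yl}methoxy)-8-methoxy-2H-chromen-2-one; 14 2-methylbut-2-ene
Product: 15 7-({(2R,3R)-3-[(2R)-2-hydroxy-4-methylpent-3-en-1-yl]-3-methyloxiran-2-yl}methoxy)-8-methoxy-2H-chromen-2-one (CNP0223665.1)
Conditions: Grubbs second-generation catalyst (5 mol%), 1,4-benzoquinone (10 mol%), 2-methylbut-2-ene–CH2Cl2 (1:1), 40 °C, sealed tube
Reagents that add atoms: none
Why: Olefin cross-metathesis with 2-methylbut-2-ene should turn the terminal vinyl group into the isobutenyl group with loss of propene, the conjugated cis-olefin of the coumarin being inert to the ruthenium carbene and no stereocentre being touched.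

**Compound list**

1 | acrolein (prop-2-enal) | C=CC=O | starting material
2 | propargyl bromide (3-bromoprop-1-yne) | C#CCBr | starting material
3 | allenylzinc bromide (propa-1,2-dien-1-ylzinc bromide) | C=C=C[Zn]Br | intermediate
4 | rac-hex-1-en-5-yn-3-ol | C#CCC(O)C=C | intermediate
5 | (3R)-hex-1-en-5-yn-3-ol | C#CC[C@@H](O)C=C | intermediate
6 | dimethylaluminium alkoxide of (1E,4R)-1-(dimethylalumanyl)-2-methylhexa-1,5-dien-4-ol | C[Al](C)/C=C(\C)C[C@@H](O[Al](C)C)C=C | intermediate
7 | (1E,4R)-1-iodo-2-methylhexa-1,5-dien-4-ol | I/C=C(\C)C[C@@H](O)C=C | intermediate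
8 | 7-hydroxy-8-methoxy-2H-chromen-2-one (hydrangetin) | COc1c(O)ccc2ccc(=O)oc12 | starting material
9 | tert-butyl bromoacetate | CC(C)(C)OC(=O)CBr | starting material
10 | tert-butyl 2-[(8-methoxy-2-oxo-2H-chromen-7-yl)oxy]acetate | COc1c(OCC(=O)OC(C)(C)C)ccc2ccc(=O)oc12 | intermediate
11 | 2-[(8-methoxy-2-oxo-2H-chromen-7-yl)oxy]acetic acid | COc1c(OCC(=O)O)ccc2ccc(=O)oc12 | intermediate
12 | 7-{[(2E,5R)-5-hydroxy-3-methylhepta-2,6-dien-1-yl]oxy}-8-methoxy-2H-chromen-2-one | COc1c(OC/C=C(\C)C[C@@H](O)C=C)ccc2ccc(=O)oc12 | intermediate
13 | 7-({(2R,3R)-3-[(2R)-2-hydroxybut-3-en-1-yl]-3-methyloxiran-2-yl}methoxy)-8-methoxy-2H-chromen-2-one | COc1c(OC[C@H]2O[C@]2(C)C[C@@H](O)C=C)ccc2ccc(=O)oc12 | intermediate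
14 | 2-methylbut-2-ene | CC=C(C)C | starting material
15 | 7-({(2R,3R)-3-[(2R)-2-hydroxy-4-methylpent-3-en-1-yl]-3-methyloxiran-2-yl}methoxy)-8-methoxy-2H-chromen-2-one | COc1c(OC[C@H]2O[C@]2(C)C[C@@H](O)C=C(C)C)ccc2ccc(=O)oc12 | target

**Step count and risks**

Total step count: 8. Longest linear sequence: 6 (steps 1, 2, 3, 6, 7, 8).

Steps most likely to fail:

Step 6. The C1' radical may add to the C3=C4 bond of a second coumarin (Giese-type oligomerisation), or the excited photocatalyst may sensitise coumarin [2+2] dimerisation, before nickel captures the radical. The fallback replaces the radical by a two-electron transmetalation and sets out from 8 and 7. O-Alkylation of 8 with (iodomethyl)tributylstannane (K2CO3, DMF) should give tributyl{[(8-methoxy-2-oxo-2H-chromen-7-yl)oxy]methyl}stannane F1, in which tin reverses the polarity of C1'. Migita–Kosugi–Stille coupling of F1 with 7 (Pd2(dba)3, AsPh3, CuI, DMF, 60 °C) should then form the same bond with retention of the olefin geometry and come back to the route at 12.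

Step 7. Oxygen transfer to an olefin deactivated by the allylic aryloxy group may be slow and poorly face-selective, and the lactone may open at the basic pH that the dioxirane cycle needs. The fallback sets out from 12 and swaps the free chiral dioxirane for metal-bound, hydroxyl-directed delivery. A vanadium catalyst with a chiral bis-hydroxamic acid ligand (VO(OiPr)3, ligand, cumene hydroperoxide, toluene, 0 °C) should bind the C5' alkoxide and deliver oxygen intramolecularly to the homoallylic trisubstituted olefin under non-basic conditions. The ligand enantiomer is chosen so that ligand and carbinol together favour the (2'R,3'R) face. This comes back to the route at 13 without any new compound.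

Step 8. A ruthenium hydride formed from the catalyst may isomerise the secondary allylic alcohol to the ethyl ketone, or metathesis may stall at the hindered carbinol-substituted olefin. The fallback builds the isobutenyl group by carbonyl olefination and sets out from 13. Silylation (Et3SiCl, imidazole, CH2Cl2) should give the C5' triethylsilyl ether of 13 F2. Lemieux–Johnson cleavage of its vinyl group (OsO4 cat., NaIO4, 2,6-lutidine, dioxane–water) should give the α-silyloxy aldehyde F3. Wittig olefination with isopropylidenetriphenylphosphorane (from isopropyltriphenylphosphonium iodide and n-BuLi, THF, −78 °C) should give the C5' triethylsilyl ether of 15 F4. Desilylation (TBAF buffered with AcOH, THF, 0 °C) then comes back to the route at 15.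

**Further compounds**

F1 | step 6 | tributyl{[(8-methoxy-2-oxo-2H-chromen-7-yl)oxy]methyl}stannane | COc1c(OC[Sn](CCCC)(CCCC)CCCC)ccc2ccc(=O)oc12
F0 | step 7 | none | none
F2 | step 8 | 8-methoxy-7-({(2R,3R)-3-methyl-3-[(2R)-2-(triethylsilyloxy)but-3-en-1-yl]oxiran-2-yl}methoxy)-2H-chromen-2-one | COc1c(OC[C@H]2O[C@]2(C)C[C@@H](O[Si](CC)(CC)CC)C=C)ccc2ccc(=O)oc12
F3 | step 8 | (2R)-3-[(2R,3R)-3-{[(8-methoxy-2-oxo-2H-chromen-7-yl)oxy]methyl}-2-methyloxiran-2-yl]-2-(triethylsilyloxy)propanal | COc1c(OC[C@H]2O[C@]2(C)C[C@@H](O[Si](CC)(CC)CC)C=O)ccc2ccc(=O)oc12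
F4 | step 8 | 8-methoxy-7-({(2R,3R)-3-methyl-3-[(2R)-4-methyl-2-(triethylsilyloxy)pent-3-en-1-yl]oxiran-2-yl}methoxy)-2H-chromen-2-one | COc1c(OC[C@H]2O[C@]2(C)C[C@@H](O[Si](CC)(CC)CC)C=C(C)C)ccc2ccc(=O)oc12
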